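**Retrosynthetic overview**
- Numbering: ring A = C1–C5 plus C10, and ring B = C5–C10. C4 is CMe2, C8 is C(CH3)OH, and C9 carries C11, the first chain carbon.
- Feature used: the decalin is cis-fused. C5–H, the C10 methyl and the C9–C11 bond all lie on the β face of ring B, and the 8-OH lies on the α face. An endo [4+2] addition of an E-diene across a C5=C10 ring alkene gives this all-cis triad if C10 carries CHO in place of CH3.
- Disconnections: C11–C12 (α-sulfonyl carbanion plus farnesyl bromide, then desulfonylation). C8–OH (anti, Markovnikov hydration of C7=C8). C10–CH3 from C10–CHO (Wolff–Kishner). C5–C6 and C9–C10 (enantioselective Diels–Alder).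
- Ring order: ring A is bought as 2,2-dimethylcyclohexanone, ring B is closed by the cycloaddition, and the acyclic C15 chain is attached last.

Key step: step 6

Assumption: the (R)-diphenylprolinol-derived catalyst is taken, from the formyl C–H···O model for α-substituted enals, to leave the Si face of C10 open. This is to be checked by X-ray analysis (anomalous dispersion of sulfur) at the sulfone stage of step 10, and the equally available (S)-catalyst would replace it with no other change if the check required it.

**Step 1**
Reactants: 1 2,2-dimethylcyclohexanone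
Product: 2 (Z)-6-(hydroxymethylene)-2,2-dimethylcyclohexanone
Conditions: NaH, HCO2Et, cat. EtOH, Et2O, 0 °C to rt; then 1 M HCl
Reagents that add atoms: ethyl formate, CCOC=O
Why: Crossed Claisen condensation (α-formylation): C2 is quaternary, so only C6 can enolise, and formation of the stabilised sodium salt of the β-keto aldehyde drives the equilibrium to one regioisomer.

**Step 2**
Reactants: 2 (Z)-6-(hydroxymethylene)-2,2-dimethylcyclohexanone
Product: 3 (E)-6-(isopropoxymethylene)-2,2-dimethylcyclohexanone
Conditions: i-PrI, K2CO3, acetone, reflux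
Reagents that add atoms: 2-iodopropane, CC(C)I
Why: O-alkylation of the potassium salt of a vinylogous acid with a secondary iodide should give the enol ether rather than the C-alkylated ketone, and the alkene geometry does not matter because it is lost in step 3.

**Step 3**
Reactants: 3 (E)-6-(isopropoxymethylene)-2,2-dimethylcyclohexanone
Product: 5 3,3-dimethylcyclohex-1-ene-1-carbaldehyde, via alkoxymethylene carbinol 4 (not isolated)
Conditions: LiAlH4, Et2O, 0 °C; then 2 M HCl, THF–H2O, rt
Reagents that add atoms: water, O
Why: 1,2-Hydride reduction of the vinylogous ester, acid-induced loss of the allylic hydroxyl and hydrolysis of the resulting oxocarbenium ion make up the classical 1,3-carbonyl transposition, which puts CHO on the former C6 and the ring alkene CH next to CMe2, and the carbinol centre of 4 disappears.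

**Step 4**
Reactants: 6 (E)-3-methylpent-2-en-4-yn-1-ol
Product: 7 TBS ether of (E)-3-methylpent-2-en-4-yn-1-ol
Conditions: TBSCl, imidazole, CH2Cl2, 0 °C to rt
Reagents that add atoms: tert-butyldimethylsilyl chloride, CC(C)(C)[Si](C)(C)Cl
Why: Standard imidazole-promoted silylation of a primary alcohol gives an ether that binds the Lewis acid of step 6 only weakly and is inert to hydrogenation.

**Step 5**
Reactants: 7 TBS ether of (E)-3-methylpent-2-en-4-yn-1-ol
Product: 8 (E)-1-(tert-butyldimethylsilyloxy)-3-methylpenta-2,4-diene
Conditions: H2 (1 atm, stopped at 1 equiv), Lindlar catalyst, quinoline, hexane, rt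
Reagents that add atoms: none
Why: Lindlar semihydrogenation of the terminal alkyne stops at the vinyl group when uptake is limited, and the E-trisubstituted alkene bought in 6 is untouched, so C11 takes the outside position of the s-cis diene.

**Step 6**
Reactants: 5 3,3-dimethylcyclohex-1-ene-1-carbaldehyde; 8 (E)-1-(tert-butyldimethylsilyloxy)-3-methylpenta-2,4-diene
Product: 9 cis-fused adduct (10β-CHO 5β-H 9β-CH2OTBS C7=C8 alkene bearing the 8-methyl)
Conditions: (R)-B-o-tolyl oxazaborolidine from (R)-α,α-diphenylprolinol (20 mol %), Tf2NH (18 mol %), 8 (2 equiv), CH2Cl2 (ca. 2 M), −78 to −20 °C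
Reagents that add atoms: none
Why: The N-protonated oxazaborolidine binds the formyl oxygen of s-trans 5 and lowers the enal LUMO, and the [4π+2π] cycloaddition, suprafacial on both partners, then runs concerted but asynchronous, with the free CH2 terminus C6 of 8 bonding first to the electrophilic β-carbon C5 and the C9–C10 bond closing after it. The closest known reaction type is the oxazaborolidinium-catalysed enantioselective Diels–Alder reaction of α-substituted and cycloalkene-1-carbaldehydes with 1-substituted dienes, supported by Lewis acid Diels–Alder reactions of 4,4-dimethylcyclohex-2-enone in which a quaternary carbon beside the β-carbon is tolerated, although the present pair is more hindered than either. Ring B (C5–C10) is closed as a cyclohexene by intermolecular [4+2] annulation onto intact ring A, forming C5–C6 and C9–C10 and leaving the C7=C8 alkene with its methyl on C8. At C5 and C10, suprafacial addition to the ring alkene keeps H5 and CHO cis and so gives the cis fusion, at C9 the CHO-endo transition state with the E-diene places C11 cis to CHO, and the absolute sense comes from the catalyst aryl group covering one enal face so that the diene adds to the Si face of C10. The step needs ortho regiochemistry, endo selectivity and one enal face: the polarised C5 next to CMe2 should accept only the unsubstituted diene terminus, the 1-substituent directs the same way while the 8-methyl opposes it only weakly, and ring A with its gem-dimethyl group is too bulky to lie under the diene, which leaves the endo position to CHO.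

**Step 7**
Reactants: 9 cis-fused adduct
Product: 12 5-epi-drimenol (cis-fused drim-7-en-11-ol), via hydrazone 10 (not isolated), via silyl ether 11 (not isolated)
Conditions: N2H4·H2O (excess), KOH, diethylene glycol, Ar, 130 °C, then distil to 205 °C
Reagents that add atoms: none
Why: Wolff–Kishner reduction under Huang-Minlon conditions is the standard way to turn a hindered angular aldehyde into an angular methyl group, since C10 is quaternary and cannot epimerise, the isolated C7=C8 alkene is inert to base, and hot KOH in glycol also cleaves the primary silyl ether.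

**Step 8**
Reactants: 12 5-epi-drimenol
Product: 14 cis-fused drimane-8α,11-diol, via organomercurial 13 (not isolated)
Conditions: Hg(OAc)2, THF–H2O (1:1), rt; then 3 M NaOH, NaBH4, 0 °C
Reagents that add atoms: water, O
Why: Oxymercuration–demercuration: in the ring B half-chair that keeps C4 equatorial and C11 pseudoaxial, Hg(II), guided by the 11-OH, bridges the β face and water attacks the tertiary C8 axially from the α face, which is the only opening that is both Markovnikov and trans-diaxial (Fürst–Plattner), so the 8-OH is set trans to C11 and the radical demercuration leaves C7 as CH2.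

**Step 9**
Reactants: 14 cis-fused drimane-8α,11-diol
Product: 15 11-phenylthio-8α-ol
Conditions: PhSSPh, n-Bu3P, THF, rt to 50 °C
Reagents that add atoms: diphenyl disulfide, c1ccc(cc1)SSc1ccccc1
Why: In this Mitsunobu-type thioether synthesis from a disulfide and a trialkylphosphine only the primary 11-OH can form the alkoxyphosphonium salt, which thiolate displaces by SN2 at C11 without touching a stereocentre, while the tertiary 8-OH, anti to C11, neither reacts nor closes an oxetane.

**Step 10**
Reactants: 15 11-phenylthio-8α-ol
Product: 16 11-phenylsulfonyl-8α-ol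
Conditions: 30% H2O2, (NH4)6Mo7O24·4H2O (cat.), EtOH, 0 °C to rt
Reagents that add atoms: hydrogen peroxide, OO
Why: Molybdate-catalysed peroxide oxidation takes the sulfide through the sulfoxide to the sulfone, and at this stage the molecule has no alkene and only a tertiary alcohol, so nothing else can be oxidised.

**Step 11**
Reactants: 16 11-phenylsulfonyl-8α-ol; 17 (2E,6E)-farnesyl bromide
Product: 19 C11-farnesylated sulfone (C11 epimers), via dilithio dianion 18 (not isolated)
Conditions: n-BuLi (2.2 equiv), THF–DMPU, −78 to −30 °C; 17, −78 to −20 °C; H2O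
Reagents that add atoms: none
Why: Alkylation of an α-sulfonyl carbanion with an allylic bromide (SN2 at the primary carbon, E-alkenes retained) forms C11–C12, the hindered tertiary lithium alkoxide made by the first equivalent of base is a far poorer nucleophile than the carbanion, and the new C11 centre may form as a mixture because step 12 erases it.

**Step 12**
Reactants: 19 C11-farnesylated sulfone
Product: 20 target CNP0389811.1
Conditions: 6% Na(Hg), Na2HPO4, MeOH–THF, −20 to 0 °C
Reagents that add atoms: none
Why: Buffered sodium amalgam desulfonylation by electron transfer replaces C–SO2Ph by C–H, the sulfone is homoallylic rather than allylic so no alkene should migrate, the 8-OH is γ to C11 and cannot be eliminated, and both C11 epimers converge on 20.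

**Compound list**
1 | 2,2-dimethylcyclohexanone | CC1(C)CCCCC1=O | starting material
2 | (Z)-6-(hydroxymethylene)-2,2-dimethylcyclohexanone (chelated enol form) | O/C=C1/CCCC(C)(C)C1=O | intermediate
3 | (E)-6-(isopropoxymethylene)-2,2-dimethylcyclohexanone | CC(C)O/C=C1\CCCC(C)(C)C1=O | intermediate
4 | (E)-6-(isopropoxymethylene)-2,2-dimethylcyclohexan-1-ol, racemic, not isolated | CC(C)O/C=C1\CCCC(C)(C)C1O | intermediate
5 | 3,3-dimethylcyclohex-1-ene-1-carbaldehyde | O=CC1=CC(C)(C)CCC1 | intermediate
6 | (E)-3-methylpent-2-en-4-yn-1-ol | C#C/C(C)=C/CO | starting material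
7 | (E)-1-(tert-butyldimethylsilyloxy)-3-methylpent-2-en-4-yne | C#C/C(C)=C/CO[Si](C)(C)C(C)(C)C | intermediate
8 | (E)-1-(tert-butyldimethylsilyloxy)-3-methylpenta-2,4-diene | C=C/C(C)=C/CO[Si](C)(C)C(C)(C)C | intermediate
9 | cis-fused Diels–Alder adduct: angular 10β-CHO, 5β-H, 9β-CH2OTBS, C7=C8 with 8-methyl | CC(C)(C)[Si](C)(C)OC[C@@H]1[C@@]2(C=O)CCCC(C)(C)[C@H]2CC=C1C | intermediate
10 | (E)-hydrazone of 9, not isolated | CC(C)(C)[Si](C)(C)OC[C@@H]1[C@@]2(/C=N/N)CCCC(C)(C)[C@H]2CC=C1C | intermediate
11 | 5-epi-drimenol TBS ether (10β-CH3), not isolated | CC(C)(C)[Si](C)(C)OC[C@@H]1[C@@]2(C)CCCC(C)(C)[C@H]2CC=C1C | intermediate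
12 | 5-epi-drimenol: cis-fused drim-7-en-11-ol, with 5β-H, 10β-CH3 and 9β-CH2OH | OC[C@@H]1[C@@]2(C)CCCC(C)(C)[C@H]2CC=C1C | intermediate
13 | 7β-(acetoxymercurio)-cis-drimane-8α,11-diol, not isolated | OC[C@@H]1[C@@]2(C)CCCC(C)(C)[C@H]2C[C@H]([Hg]OC(C)=O)[C@@]1(C)O | intermediate
14 | cis-fused drimane-8α,11-diol (8α-OH, 8β-CH3) | OC[C@@H]1[C@@]2(C)CCCC(C)(C)[C@H]2CC[C@@]1(C)O | intermediate
15 | 11-phenylthio-cis-driman-8α-ol | S(C[C@@H]1[C@@]2(C)CCCC(C)(C)[C@H]2CC[C@@]1(C)O)c1ccccc1 | intermediate
16 | 11-phenylsulfonyl-cis-driman-8α-ol | O=S(=O)(C[C@@H]1[C@@]2(C)CCCC(C)(C)[C@H]2CC[C@@]1(C)O)c1ccccc1 | intermediate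
17 | (2E,6E)-farnesyl bromide | CC(C)=CCC/C(C)=C/CC/C(C)=C/CBr | starting material
18 | O,C11-dilithio derivative of 16, not isolated | [Li]C([C@@H]1[C@@]2(C)CCCC(C)(C)[C@H]2CC[C@@]1(C)O[Li])S(=O)(=O)c1ccccc1 | intermediate
19 | C11-farnesylated sulfone, mixture of C11 epimers | CC(C)=CCC/C(C)=C/CC/C(C)=C/CC([C@@H]1[C@@]2(C)CCCC(C)(C)[C@H]2CC[C@@]1(C)O)S(=O)(=O)c1ccccc1 | intermediate
20 | (1R,2R,4aR,8aS)-2,5,5,8a-tetramethyl-1-[(3E,7E)-4,8,12-trimethyltrideca-3,7,11-trien-1-yl]decahydronaphthalen-2-ol (5R,8R,9R,10S in the numbering used here) | CC(C)=CCC/C(C)=C/CC/C(C)=C/CC[C@@H]1[C@@]2(C)CCCC(C)(C)[C@H]2CC[C@@]1(C)O | target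

**Step count**
Total step count: 12. Longest linear sequence: 10 (steps 1–3 and 6–12).

**Steps most likely to fail**

1. **Step 6.**
   - Risk: bond formation next to CMe2 and at a carbon that becomes quaternary may be too slow at the temperatures where the catalyst stays selective. Acid-induced ionisation or oligomerisation of the dienyl silyl ether could then overtake the cycloaddition. Regiochemical leakage through the 8-methyl group and incomplete facial discrimination are further risks.
   - Fallback (from 5 and 8, back at 12): absolute control is given up at the cycloaddition and regained by resolution.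
   - 5 and 8 are combined with a stoichiometric, small, proton-scavenging achiral Lewis acid (EtAlCl2, CH2Cl2, −78 to −20 °C), for which the same endo and ortho arguments hold. This gives the racemic cis-fused adduct F1.
   - Wolff–Kishner reduction as in step 7, through the racemic hydrazone F2 and the racemic silyl ether F3, gives racemic 5-epi-drimenol F4.
   - Esterification with (S)-O-methylmandelic acid (DCC, DMAP, CH2Cl2) gives the (S)-O-methylmandelate of 12 F5 and the (S)-O-methylmandelate of the mirror-image alcohol F6. These are separated by chromatography or crystallisation.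
   - Saponification of F5 (LiOH, THF–H2O) returns 12.

2. **Step 8.**
   - Risk: mercuration of the hindered trisubstituted alkene may be sluggish. Water may enter from the wrong face if ring B reacts through another conformer, or the 11-OH may close onto C7 in place of water.

3. **Step 11.**
   - Risk: deprotonation at the crowded C11 may be incomplete, with ortho-lithiation of the phenyl ring competing. The aggregated dianion may alkylate slowly, and the allylic bromide may be consumed by SN2' attack or elimination.
   - Fallback (from 14 and 17, back at 20): the sulfone is replaced by an organomagnesium nucleophile, and steps 9–12 are bypassed.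
   - Appel-type iodination of the primary hydroxyl (I2, PPh3, imidazole, THF) gives the 11-iodo-8α-ol F7.
   - TESOTf with 2,6-lutidine gives the 8-O-triethylsilyl iodide F8.
   - Magnesium in Et2O gives the Grignard reagent F9.
   - Copper-catalysed allylic coupling with 17 (Li2CuCl4 cat., THF, −20 °C, attack at the primary allylic carbon) gives the 8-O-triethylsilyl ether of the target F10.
   - TBAF then gives 20.

**Further compounds**
F1 | step 6 | racemic cis-fused adduct (9 and its mirror image) | CC(C)(C)[Si](C)(C)OC[C@@H]1[C@@]2(C=O)CCCC(C)(C)[C@H]2CC=C1C.CC(C)(C)[Si](C)(C)OC[C@H]1[C@]2(C=O)CCCC(C)(C)[C@@H]2CC=C1C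
F2 | step 6 | racemic hydrazone (10 and its mirror image) | CC(C)(C)[Si](C)(C)OC[C@@H]1[C@@]2(/C=N/N)CCCC(C)(C)[C@H]2CC=C1C.CC(C)(C)[Si](C)(C)OC[C@H]1[C@]2(/C=N/N)CCCC(C)(C)[C@@H]2CC=C1C
F3 | step 6 | racemic silyl ether (11 and its mirror image) | CC(C)(C)[Si](C)(C)OC[C@@H]1[C@@]2(C)CCCC(C)(C)[C@H]2CC=C1C.CC(C)(C)[Si](C)(C)OC[C@H]1[C@]2(C)CCCC(C)(C)[C@@H]2CC=C1C
F4 | step 6 | racemic 5-epi-drimenol (12 and its mirror image) | OC[C@@H]1[C@@]2(C)CCCC(C)(C)[C@H]2CC=C1C.OC[C@H]1[C@]2(C)CCCC(C)(C)[C@@H]2CC=C1C
F5 | step 6 | (S)-O-methylmandelate of 12 | CO[C@H](C(=O)OC[C@@H]1[C@@]2(C)CCCC(C)(C)[C@H]2CC=C1C)c1ccccc1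
F6 | step 6 | (S)-O-methylmandelate of the mirror-image alcohol | CO[C@H](C(=O)OC[C@H]1[C@]2(C)CCCC(C)(C)[C@@H]2CC=C1C)c1ccccc1
F7 | step 11 | 11-iodo-cis-driman-8α-ol | IC[C@@H]1[C@@]2(C)CCCC(C)(C)[C@H]2CC[C@@]1(C)O
F8 | step 11 | 8-O-triethylsilyl ether of F7 | IC[C@@H]1[C@@]2(C)CCCC(C)(C)[C@H]2CC[C@@]1(C)O[Si](CC)(CC)CC
F9 | step 11 | Grignard reagent from F8 | I[Mg]C[C@@H]1[C@@]2(C)CCCC(C)(C)[C@H]2CC[C@@]1(C)O[Si](CC)(CC)CC
F10 | step 11 | 8-O-triethylsilyl ether of 20 | CC(C)=CCC/C(C)=C/CC/C(C)=C/CC[C@@H]1[C@@]2(C)CCCC(C)(C)[C@H]2CC[C@@]1(C)O[Si](CC)(CC)CC
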